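**Plan**

- Retrosynthetic cuts, in order: the C6–O acyl bond (acylation); the C6–H bond (ketone reduction); the C6 carbonyl, unmasked from an exocyclic methylene (ozonolysis); the butenolide O1–C2 and C3=C3a bonds (α-hydroxy ketone plus a two-carbon ylide); the ring bond C7–C7a (carbonyl-ene closure); then the open chain back to isobutyronitrile, methallyl chloride and an acetyl anion equivalent.
- Enabling feature (benzofuranone numbering): C7a carries O and CH3 and sits next to sp2 C3a, so C3a/C7a can be a vicinal diketone that binds a metal through both oxygens. C7a(O)–C7H2–C6(O) is a 1,3-dioxygen (aldol-type) array, so C6/C7 can arrive as a 2-methylallyl ene donor whose methyl becomes an exocyclic methylene, a masked C6 ketone. The C4 gem-dimethyl group aids closure.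
- Forward order: acyclic ene-dione, then the six-membered carbocycle (sets C7a), then the butenolide ring, then C6=O unmasked, reduced and acylated.
- Stereochemistry: C7a (R) from a chiral bis(oxazoline)–copper catalyst in the ring closure; C6 (S) from substrate-controlled equatorial hydride delivery.
- Helpers removed later: the C3a ketone (chelating activator, consumed in the Wittig closure) and the extra methylene carbon (lost as formaldehyde).

Key step: step 3

Assumption: the facial sense in step 3 is assigned by analogy with additions to copper-bound pyruvate; if the opposite sense were found, the (S,S)-ligand would be used with no other change.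

**Step 1**
Reactants: 1 isobutyronitrile; 2 3-chloro-2-methylprop-1-ene (methallyl chloride)
Product: 4 2,2,4-trimethylpent-4-enenitrile, via lithiated isobutyronitrile 3 (not isolated)
Conditions: LiN(i-Pr)2, THF, −78 °C; then 2, −78 °C to rt
Reagents that add atoms: none
Why: SN2 C-alkylation of the lithiated nitrile (a keteniminate with no second acidic site) by the allylic chloride should build the gem-dimethyl quaternary carbon; no stereocenter is formed.

**Step 2**
Reactants: 4 2,2,4-trimethylpent-4-enenitrile; 5 ethyl vinyl ether (ethoxyethene)
Product: 8 4,4,6-trimethylhept-6-ene-2,3-dione, via N-lithio ketimine 6 (not isolated), via ethoxy enone 7 (not isolated)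
Conditions: 5, t-BuLi, THF, −78 to 0 °C; then 4, −78 °C to rt; then 1 M aq. HCl, THF, 0 °C to rt
Reagents that add atoms: water, O
Why: Nucleophilic acylation with 1-ethoxyvinyllithium (an acetyl anion equivalent) should add once to the non-enolisable nitrile, and mild aqueous acid should hydrolyse both the imine and the enol ether to the vicinal diketone; no stereocenter is formed.

**Step 3**
Reactants: 8 4,4,6-trimethylhept-6-ene-2,3-dione
Product: 9 (2R)-2-hydroxy-2,6,6-trimethyl-4-methylidenecyclohexan-1-one
Conditions: [Cu((R,R)-t-Bu-box)](SbF6)2 (10 mol %; (R,R)-t-Bu-box = 2,2'-(propane-2,2-diyl)bis[(4R)-4-tert-butyl-4,5-dihydro-1,3-oxazole]), CH2Cl2, 4 Å MS, 0 °C to rt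
Reagents that add atoms: none
Why: Proposed new method: an intramolecular carbonyl-ene reaction of type 2, in which the s-cis 1,2-diketone binds divalent copper through both oxygens in a square-planar chelate, the CH2 terminus of the 2-methylallyl unit attacks the activated acetyl carbonyl carbon, and a methyl hydrogen passes to oxygen in a concerted six-centre array, leaving the exocyclic methylene. The closest known reaction types are the bis(oxazoline)–copper-catalysed enantioselective carbonyl-ene reactions of pyruvates and glyoxylates with 1,1-disubstituted alkenes and the ene cyclisation of unsaturated alpha-keto esters under the same catalysts; a substrate whose second chelating carbonyl is a ketone lying inside the tether has not been shown. The six-membered carbocycle should close in the 6-exo-trig mode at the carbonyl (ene unit tethered through its central carbon), helped by the gem-dimethyl group. The new quaternary carbinol centre is catalyst-controlled: the tert-butyl groups of the ligand shield one face of the chelated acetyl carbonyl, and by analogy with pyruvate the (R,R)-ligand should expose the face that leads to the (R)-alcohol. The step needs site selectivity for the acetyl over the neopentyl-type carbonyl (less hindered, and attack on the other carbonyl would require a five-membered type 2 closure), hydrogen transfer from the methyl and not from the ring CH2 (geometry of the bicyclic ene transition state), and suppression of the uncatalysed background (low temperature, non-coordinating SbF6 counter-ion).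

**Step 4**
Reactants: 9 (2R)-2-hydroxy-2,6,6-trimethyl-4-methylidenecyclohexan-1-one; 10 (triphenylphosphoranylidene)ketene (Bestmann ylide)
Product: 12 (7aR)-4,4,7a-trimethyl-6-methylidene-5,6,7,7a-tetrahydro-1-benzofuran-2(4H)-one, via ester ylide 11 (not isolated)
Conditions: toluene, 110 °C
Reagents that add atoms: none
Why: In the Bestmann addition–intramolecular Wittig cascade the tertiary hydroxyl should add across the cumulated ylide to give a stabilised ester ylide held next to the hindered ketone, which closes the butenolide with loss of Ph3PO while the exocyclic methylene keeps the future C6 carbonyl out of reach of the ylide; the quaternary centre is untouched.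

**Step 5**
Reactants: 12 (7aR)-4,4,7a-trimethyl-6-methylidene-5,6,7,7a-tetrahydro-1-benzofuran-2(4H)-one
Product: 14 (7aR)-4,4,7a-trimethyl-7,7a-dihydro-1-benzofuran-2,6(4H,5H)-dione (dehydrololiolide), via spiro ozonide 13 (not isolated)
Conditions: O3, CH2Cl2, −78 °C (to first persistent blue); then Me2S, −78 °C to rt
Reagents that add atoms: ozone, [O-][O+]=O
Why: Ozonolysis with reductive work-up should cleave the isolated 1,1-disubstituted alkene much faster than the electron-poor conjugated butenolide double bond, unmasking the C6 ketone under neutral conditions; no stereocenter is changed.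

**Step 6**
Reactants: 14 (7aR)-4,4,7a-trimethyl-7,7a-dihydro-1-benzofuran-2,6(4H,5H)-dione
Product: 16 (6S,7aR)-6-hydroxy-4,4,7a-trimethyl-5,6,7,7a-tetrahydro-1-benzofuran-2(4H)-one ((−)-loliolide), via lithium alkoxide 15 (not isolated)
Conditions: LiBH(s-Bu)3 (1.1 equiv), THF, −78 °C; then AcOH, −78 °C to rt
Reagents that add atoms: none
Why: In this substrate-controlled reduction the bulky borohydride should attack the cyclohexanone from the equatorial direction, because the axial trajectory is blocked by the syn-axial methyl groups at C4 and C7a; this gives the axial (6S) alcohol cis to the 7a-methyl group, and the beta,beta-disubstituted butenolide should be inert at −78 °C.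

**Step 7**
Reactants: 16 (−)-loliolide; 17 hexadecanoyl chloride (palmitoyl chloride)
Product: 18 (6S,7aR)-4,4,7a-trimethyl-2-oxo-2,4,5,6,7,7a-hexahydro-1-benzofuran-6-yl hexadecanoate ((−)-3-O-palmitoylloliolide)
Conditions: pyridine, DMAP (0.1 equiv), CH2Cl2, 0 °C to rt
Reagents that add atoms: none
Why: DMAP-catalysed acylation (nucleophilic catalysis) of the secondary axial alcohol by the acid chloride should proceed with retention at C6 and leave the lactone untouched.

**Compound list**

1 | isobutyronitrile | CC(C)C#N | starting material
2 | 3-chloro-2-methylprop-1-ene | C=C(C)CCl | starting material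
3 | lithiated isobutyronitrile (N-lithio keteniminate) | CC(C)=C=N[Li] | intermediate
4 | 2,2,4-trimethylpent-4-enenitrile | C=C(C)CC(C)(C)C#N | intermediate
5 | ethyl vinyl ether | C=COCC | starting material
6 | lithium 2-ethoxy-4,4,6-trimethylhepta-1,6-dien-3-iminide | C=C(C)CC(C)(C)C(=N[Li])C(=C)OCC | intermediate
7 | 2-ethoxy-4,4,6-trimethylhepta-1,6-dien-3-one | C=C(C)CC(C)(C)C(=O)C(=C)OCC | intermediate
8 | 4,4,6-trimethylhept-6-ene-2,3-dione | CC(=O)C(=O)C(C)(C)CC(C)=C | intermediate
9 | (2R)-2-hydroxy-2,6,6-trimethyl-4-methylidenecyclohexan-1-one | C[C@@]1(O)CC(=C)CC(C)(C)C1=O | intermediate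
10 | (triphenylphosphoranylidene)ketene | O=C=C=P(c1ccccc1)(c1ccccc1)c1ccccc1 | starting material
11 | (1R)-1,3,3-trimethyl-5-methylidene-2-oxocyclohexyl (triphenyl-λ5-phosphanylidene)acetate | C[C@@]1(OC(=O)C=P(c2ccccc2)(c2ccccc2)c2ccccc2)CC(=C)CC(C)(C)C1=O | intermediate
12 | (7aR)-4,4,7a-trimethyl-6-methylidene-5,6,7,7a-tetrahydro-1-benzofuran-2(4H)-one | C=C1CC(C)(C)C2=CC(=O)O[C@]2(C)C1 | intermediate
13 | spiro 1,2,4-trioxolane (ozonide) at C6 of compound 12 | O1COC2(O1)CC(C)(C)C3=CC(=O)O[C@]3(C)C2 | intermediate
14 | (7aR)-4,4,7a-trimethyl-7,7a-dihydro-1-benzofuran-2,6(4H,5H)-dione | O=C1CC(C)(C)C2=CC(=O)O[C@]2(C)C1 | intermediate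
15 | lithium (6S,7aR)-4,4,7a-trimethyl-2-oxo-2,4,5,6,7,7a-hexahydro-1-benzofuran-6-olate | [Li]O[C@H]1CC(C)(C)C2=CC(=O)O[C@]2(C)C1 | intermediate
16 | (6S,7aR)-6-hydroxy-4,4,7a-trimethyl-5,6,7,7a-tetrahydro-1-benzofuran-2(4H)-one ((−)-loliolide) | O[C@H]1CC(C)(C)C2=CC(=O)O[C@]2(C)C1 | intermediate
17 | hexadecanoyl chloride | CCCCCCCCCCCCCCCC(=O)Cl | starting material
18 | (6S,7aR)-4,4,7a-trimethyl-2-oxo-2,4,5,6,7,7a-hexahydro-1-benzofuran-6-yl hexadecanoate | CCCCCCCCCCCCCCCC(=O)O[C@H]1CC(C)(C)C2=CC(=O)O[C@]2(C)C1 | target

**Totals**

Total step count: 7. Longest linear sequence: 7 steps (from isobutyronitrile).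

**Steps most likely to fail**

Step 3. Enantiofacial discrimination may be poor on a diketone whose second carbonyl lies in the tether, turnover may stall because the alpha-ketol product chelates the catalyst, or a stepwise cationic closure may lose a proton into the ring. The fallback sets out from 8 and comes back at 9. Sc(OTf)3 (10 mol %, CH2Cl2, rt) should promote the same type 2 carbonyl-ene closure without stereocontrol to give racemic 2-hydroxy-2,6,6-trimethyl-4-methylidenecyclohexan-1-one F1. Preparative chromatography on a chiral stationary phase (cellulose tris(3,5-dimethylphenylcarbamate)) should then deliver 9, and (2S)-2-hydroxy-2,6,6-trimethyl-4-methylidenecyclohexan-1-one F2 is set aside.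

Step 4. The hindered tertiary hydroxyl may add slowly to the cumulated ylide, the stabilised ylide may fail to engage the doubly neopentyl ketone, and prolonged heating may allow alpha-ketol rearrangement. The fallback sets out from 9 and comes back at 12. Acylation with bromoacetyl bromide (pyridine, CH2Cl2, 0 °C) should give (1R)-1,3,3-trimethyl-5-methylidene-2-oxocyclohexyl bromoacetate F3. Arbuzov reaction with P(OEt)3 (neat, 100 °C) should give (1R)-1,3,3-trimethyl-5-methylidene-2-oxocyclohexyl (diethoxyphosphoryl)acetate F4. NaH (THF, 0 °C to rt) should then close the butenolide by intramolecular Horner–Wadsworth–Emmons olefination through the more nucleophilic phosphonate carbanion, giving 12.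

Step 2. Addition to the hindered nitrile may be incomplete, and the aqueous acid needed for hydrolysis may trigger premature, racemic ring closure of the diketone. The fallback sets out from 4 and comes back at 8, with no acid present once the diketone exists. EtMgBr (CuBr 2 mol %, THF, reflux) should give bromomagnesium 4,4,6-trimethylhept-6-en-3-iminide F5, hydrolysed with aqueous HCl to 4,4,6-trimethylhept-6-en-3-one F6. LiN(i-Pr)2 (THF, −78 °C) should give lithium (Z)-4,4,6-trimethylhepta-2,6-dien-3-olate F7, which is hydroxylated with 2-(phenylsulfonyl)-3-phenyloxaziridine to racemic 2-hydroxy-4,4,6-trimethylhept-6-en-3-one F8. Dess–Martin periodinane (NaHCO3, CH2Cl2, rt) should then give 8.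

**Further compounds**

F1 | step 3 | racemic 2-hydroxy-2,6,6-trimethyl-4-methylidenecyclohexan-1-one | CC1(O)CC(=C)CC(C)(C)C1=O
F2 | step 3 | (2S)-2-hydroxy-2,6,6-trimethyl-4-methylidenecyclohexan-1-one | C[C@]1(O)CC(=C)CC(C)(C)C1=O
F3 | step 4 | (1R)-1,3,3-trimethyl-5-methylidene-2-oxocyclohexyl bromoacetate | C[C@@]1(OC(=O)CBr)CC(=C)CC(C)(C)C1=O
F4 | step 4 | (1R)-1,3,3-trimethyl-5-methylidene-2-oxocyclohexyl (diethoxyphosphoryl)acetate | C[C@@]1(OC(=O)CP(=O)(OCC)OCC)CC(=C)CC(C)(C)C1=O
F5 | step 2 | bromomagnesium 4,4,6-trimethylhept-6-en-3-iminide | CCC(=N[Mg]Br)C(C)(C)CC(C)=C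
F6 | step 2 | 4,4,6-trimethylhept-6-en-3-one | CCC(=O)C(C)(C)CC(C)=C
F7 | step 2 | lithium (Z)-4,4,6-trimethylhepta-2,6-dien-3-olate | C/C=C(\O[Li])C(C)(C)CC(C)=C
F8 | step 2 | racemic 2-hydroxy-4,4,6-trimethylhept-6-en-3-one | CC(O)C(=O)C(C)(C)CC(C)=C
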